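Readings and results were computed for substances that don't exist; noise was put on by code.

Look first at late times: the last readings of the winter run and the spring run no longer rise, and what they still tell you is the ratio of left-handed to right-handed product.

in all of them: left-handed substrate 0.072 M; right-handed substrate 0.072 M; impurity 0.92 mM

| flask | solid reagent | precatalyst | temperature | remark | time |
|---|---|---|---|---|---|
| winter | 0.30 equiv | 2.5 mol% | −15 °C | run made earlier |  |
| spring | 0.45 equiv | 2.5 mol% | 35 °C | run made earlier |  |
| dusk | 0.60 equiv | 1.2 mol% | −15 °C | run made earlier |  |
| grey | 0.600 equiv | 2.5 mol% | 80 °C |  | 2.5 min |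
| teal | 0.600 equiv | 2.5 mol% | −10 °C |  | 2.5 min |
| red | 0.600 equiv | 2.5 mol% | 50 °C |  | 2.5 min |
| blue | 0.600 equiv | 2.5 mol% | 20 °C |  | 2.5 min |

| run | time / min | left-handed product / % | right-handed product / % |
|---|---|---|---|
| winter | 30.0 | 0 | 7 |
| winter | 80.0 | 2 | 12 |
| winter | 150 | 3 | 12 |
| winter | 240 | 1 | 10 |
| spring | 5.00 | 9 | 3 |
| spring | 10.0 | 16 | 4 |
| spring | 15.0 | 17 | 3 |
| spring | 20.0 | 15 | 4 |
| dusk | 60.0 | 3 | 1 |
| dusk | 120 | 0 | 1 |
| dusk | 180 | 0 | 1 |
| dusk | 240 | 3 | 0 |

(readings scatter by 1.5 percentage points)

- free catalyst is single-handed; left-handed substrate and right-handed substrate are mirror images of each other, charged as a racemate, each of them at the stated concentration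
- solid reagent is a solid; its amount is given per volume of the solution
- at the start none of the solid reagent is in solution

1. the flask with the highest share of left-handed product in all that became left-handed product or right-handed product ("all alike" if they lie within 1.5 percentage points) (grey / teal / red / blue / all alike)
2. share of left-handed product in all that became left-handed product or right-handed product, grey
3. share of left-handed product in all that became left-handed product or right-handed product, teal
4. share of left-handed product in all that became left-handed product or right-handed product, red
5. share of left-handed product in all that became left-handed product or right-handed product, blue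

Call that ratio s, the selectivity factor as read from product amounts, and let L = ln s. I take s as steady through a run, so you can sum each product over the four readings. That gives L = −1.92 for the winter run and 1.40 for the spring run.

Now replace the curve of L against temperature by its mean slope. Let g be the rise of L per kelvin between those two runs, 0.0665 /K; it puts the whole difference on temperature, although the solid reagent differs too, 0.30 equiv in the winter run against 0.45 equiv in the spring run. In the winter run the left-handed readings average 1.50% against a scatter of 1.5 percentage points on each reading, so its L is a rough reading.

Stepping from the winter run with g, my shares are 98.8% for grey, 91.7% for red, 60.0% for blue and 16.9% for teal, so grey stands highest.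

The forecast, holding that “temperature is the likelier cause”, says 94%, 88%, 62% and 18% in the same order, and names grey.

The flasks give 98.7% for grey, 92.3% for red, 53.0% for blue and 5.17% for teal, with grey highest.

    free catalyst + left-handed substrate ⇌ catalyst intermediate A (K = 3.50 /M, k = 420 /M/s, Ea = 44.0 kJ/mol, ΔH = 19.0 kJ/mol)
    free catalyst + right-handed substrate ⇌ catalyst intermediate B (K = 9.30 /M, k = 1400 /M/s, Ea = 44.0 kJ/mol, ΔH = −38.0 kJ/mol)
    coupling partner + catalyst intermediate A → free catalyst + left-handed product (k = 9.00 /M/s, Ea = 44.0 kJ/mol)
    coupling partner + catalyst intermediate B → free catalyst + right-handed product (k = 3.00 /M/s, Ea = 36.0 kJ/mol)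
    coupling partner + precatalyst → free catalyst + spent reagent (k = 4.90 /M/s, Ea = 53.0 kJ/mol)
    solid reagent ⇌ coupling partner, rate k6*(cs6 - [coupling partner]) while solid is left; crystals form when [coupling partner] > cs6 (solubility = 30.0 mM, k = 0.00950 /s)
    free catalyst + impurity → spent catalyst (k = 1500 /M/s, Ea = 36.0 kJ/mol)
    (constants at 20 °C)

Teal has not come to rest at 2.50 min: conversion stands at 0.326%, and 43.1% of the catalyst charged is still precatalyst. Left until 25.0 min, teal has its precatalyst down to 0% and its right-handed product up from 0.129% to 9.49%, yet the share moves from 5.17% to 5.69%. So in teal, L goes from −2.91 to −2.81 with waiting, and both lie below the −1.59 that g gave.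

For a flask like teal kept at −25 °C, step g down from the L that teal showed: L = −3.91, a share of 1.96%. That flask gives 0.935%.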